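**Retrosynthetic overview**
- The target comes from its 3‑O‑benzyl ether by hydrogenolysis (last step).
- The 3‑benzyloxy‑5,7‑dihydroxyflavone comes from unprotected phloroglucinol and an α‑benzyloxy aroylacetate in one thermal annulation. This breaks the threefold symmetry of phloroglucinol, forms C4–C4a and O1–C2, and closes the pyranone (C ring) onto the intact A ring.
- The keto ester comes from the aryl nitrile and the enolate of ethyl benzyloxyacetate.
- The (R)‑chromanol comes from achiral 6‑cyano‑2,2‑dimethylchromene by Mn(salen) epoxidation and benzylic C–O hydrogenolysis.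
- Ring order: the chroman pyran ring is bought, the stereocentre is set first, and the C ring is formed last but one step; no ring is formed after that.

Assumption: 2,2‑dimethyl‑2H‑chromene‑6‑carbonitrile and ethyl 2‑(benzyloxy)acetate are bought as catalogue compounds; phloroglucinol is the bulk aromatic feedstock.

The target's single stereocentre is (R) at C‑3 of the chroman.

Step 1
Reactants: 1 2,2‑dimethyl‑2H‑chromene‑6‑carbonitrile
Product: 2 (3R,4R)‑3,4‑epoxy‑2,2‑dimethylchromane‑6‑carbonitrile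
Conditions: (R,R)‑Jacobsen Mn(salen)Cl (2 mol%), 4‑phenylpyridine N‑oxide (10 mol%), aq NaOCl (pH 11.3), CH2Cl2, 0 °C; recrystallise to ≥99% ee
Reagents that add atoms: sodium hypochlorite, [Na+].[O-]Cl
Why: Jacobsen–Katsuki epoxidation; cis, aryl‑conjugated 2,2‑dimethylchromenes are the best substrate class for Mn(salen) oxo transfer, and the (R,R) catalyst delivers oxygen to the face giving the (3R,4R) epoxide (about 97% ee expected), so C‑3 of the target is set here.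

Step 2
Reactants: 2 (3R,4R)‑3,4‑epoxy‑2,2‑dimethylchromane‑6‑carbonitrile
Product: 3 (3R)‑3‑hydroxy‑2,2‑dimethylchromane‑6‑carbonitrile
Conditions: H2 (1 atm), 10% Pd/C, EtOAc, rt, stopped after 1 equiv H2
Reagents that add atoms: none
Why: Pd‑catalysed benzylic C–O hydrogenolysis cleaves only the C4–O bond of the aryl epoxide; C3–O is untouched, so C‑3 keeps its (R) configuration, and the aryl nitrile is not reduced at 1 atm in neutral medium.

Step 3
Reactants: 3 (3R)‑3‑hydroxy‑2,2‑dimethylchromane‑6‑carbonitrile; 4 ethyl 2‑(benzyloxy)acetate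
Product: 7 ethyl 2‑(benzyloxy)‑3‑[(3R)‑3‑hydroxy‑2,2‑dimethyl‑3,4‑dihydro‑2H‑chromen‑6‑yl]‑3‑oxopropanoate, via lithium enolate 5 (not isolated), via enamino ester 6 (not isolated)
Conditions: 4 (3 equiv), LDA (4 equiv), THF, −78 °C; then 3, −78 → 0 °C; then 2 M aq HCl, rt
Reagents that add atoms: water, O
Why: Thorpe/Blaise‑type addition of an ester enolate to a non‑enolisable aryl nitrile gives the N‑metallated enamino ester, which dilute acid hydrolyses to the β‑keto ester; one equivalent of base is spent on the hindered alcohol, the C‑3 stereocentre is remote, and the new α‑centre is labile and removed in step 4.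

Step 4
Reactants: 7 ethyl 2‑(benzyloxy)‑3‑[(3R)‑3‑hydroxy‑2,2‑dimethyl‑3,4‑dihydro‑2H‑chromen‑6‑yl]‑3‑oxopropanoate; 8 phloroglucinol (benzene‑1,3,5‑triol)
Product: 11 3‑(benzyloxy)‑5,7‑dihydroxy‑2‑[(3R)‑3‑hydroxy‑2,2‑dimethyl‑3,4‑dihydro‑2H‑chromen‑6‑yl]‑4H‑chromen‑4‑one, via acylketene 9 (not isolated), via diketone 10 (not isolated)
Conditions: 8 (3 equiv, anhydrous), minimum Ph2O, 240 °C (microwave), 10 min, N2 stream; excess 8 removed by water wash
Reagents that add atoms: none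
Why: Proposed new method: thermal, uncatalysed loss of ethanol from the β‑keto ester gives an α‑oxoketene that C‑acylates phloroglucinol (directly or by O‑acylation and thermal Fries shift), and the resulting ortho‑hydroxyaryl 1,3‑diketone cyclodehydrates to the pyranone; because all three C–H/OH pairs of phloroglucinol are equivalent only one regioisomer can form, and esterification of the free chromanol OH is reversible at this temperature while chromone formation is not; the closest known reaction is the Mentzer pyrone synthesis (catalyst‑free thermal condensation of phloroglucinol with ethyl aroylacetates to 5,7‑dihydroxyflavones), extended here to an α‑benzyloxy keto ester.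

Step 5
Reactants: 11 3‑(benzyloxy)‑5,7‑dihydroxy‑2‑[(3R)‑3‑hydroxy‑2,2‑dimethyl‑3,4‑dihydro‑2H‑chromen‑6‑yl]‑4H‑chromen‑4‑one
Product: 12 3,5,7‑trihydroxy‑2‑[(3R)‑3‑hydroxy‑2,2‑dimethyl‑3,4‑dihydro‑2H‑chromen‑6‑yl]‑4H‑chromen‑4‑one
Conditions: H2 (1 atm), 10% Pd/C, EtOAc–MeOH 1:1, rt
Reagents that add atoms: none
Why: Hydrogenolysis of the benzyl ether of the 3‑hydroxyl; the chromone C2=C3 bond, the chroman ether and the remote carbinol stereocentre are inert under these mild conditions.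

**Compound list**
1 | 2,2‑dimethyl‑2H‑chromene‑6‑carbonitrile | CC1(C)C=Cc2cc(C#N)ccc2O1 | starting material
2 | (3R,4R)‑3,4‑epoxy‑2,2‑dimethylchromane‑6‑carbonitrile [(1aR,7bR)‑2,2‑dimethyl‑1a,7b‑dihydro‑2H‑oxireno[2,3‑c]chromene‑6‑carbonitrile] | CC1(C)Oc2ccc(C#N)cc2[C@H]3O[C@@H]13 | intermediate
3 | (3R)‑3‑hydroxy‑2,2‑dimethylchromane‑6‑carbonitrile | CC1(C)Oc2ccc(C#N)cc2C[C@H]1O | intermediate
4 | ethyl 2‑(benzyloxy)acetate | CCOC(=O)COCc1ccccc1 | starting material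
5 | lithium enolate of 4 (chelated, O–Li cis to OBn) | CCO/C(O[Li])=C/OCc1ccccc1 | intermediate
6 | ethyl (E)‑3‑amino‑2‑(benzyloxy)‑3‑[(3R)‑3‑hydroxy‑2,2‑dimethyl‑3,4‑dihydro‑2H‑chromen‑6‑yl]prop‑2‑enoate (NH2 cis to the ester carbonyl) | CC1(C)Oc2ccc(/C(N)=C(\OCc3ccccc3)C(=O)OCC)cc2C[C@H]1O | intermediate
7 | ethyl 2‑(benzyloxy)‑3‑[(3R)‑3‑hydroxy‑2,2‑dimethyl‑3,4‑dihydro‑2H‑chromen‑6‑yl]‑3‑oxopropanoate (labile C‑2, epimer mixture) | CC1(C)Oc2ccc(C(=O)C(OCc3ccccc3)C(=O)OCC)cc2C[C@H]1O | intermediate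
8 | phloroglucinol (benzene‑1,3,5‑triol) | Oc1cc(O)cc(O)c1 | starting material
9 | 2‑(benzyloxy)‑3‑[(3R)‑3‑hydroxy‑2,2‑dimethyl‑3,4‑dihydro‑2H‑chromen‑6‑yl]‑3‑oxoprop‑1‑en‑1‑one (α‑oxoketene) | CC1(C)Oc2ccc(C(=O)C(OCc3ccccc3)=C=O)cc2C[C@H]1O | intermediate
10 | 2‑(benzyloxy)‑1‑[(3R)‑3‑hydroxy‑2,2‑dimethyl‑3,4‑dihydro‑2H‑chromen‑6‑yl]‑3‑(2,4,6‑trihydroxyphenyl)propane‑1,3‑dione (labile C‑2) | CC1(C)Oc2ccc(C(=O)C(OCc3ccccc3)C(=O)c4c(O)cc(O)cc4O)cc2C[C@H]1O | intermediate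
11 | 3‑(benzyloxy)‑5,7‑dihydroxy‑2‑[(3R)‑3‑hydroxy‑2,2‑dimethyl‑3,4‑dihydro‑2H‑chromen‑6‑yl]‑4H‑chromen‑4‑one | CC1(C)Oc2ccc(-c3oc4cc(O)cc(O)c4c(=O)c3OCc5ccccc5)cc2C[C@H]1O | intermediate
12 | 3,5,7‑trihydroxy‑2‑[(3R)‑3‑hydroxy‑2,2‑dimethyl‑3,4‑dihydro‑2H‑chromen‑6‑yl]‑4H‑chromen‑4‑one | CC1(C)Oc2ccc(-c3oc4cc(O)cc(O)c4c(=O)c3O)cc2C[C@H]1O | target

**Step count**
Total steps: 5. Longest linear sequence: 5 (1 → 2 → 3 → 7 → 11 → 12).

**Steps most likely to fail, with fallbacks**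

Step 4 is the riskiest. The α‑benzyloxy keto ester is untested in this thermal annulation. Possible failures are Pechmann‑type closure to a 4‑arylcoumarin, a second annulation on the product, and thermal loss of the benzyl group. The fallback sets out from 8 (and uses 3) and comes back at 10, replacing steps 3 and 4. Hoesch acylation of 8 with (benzyloxy)acetonitrile (ZnCl2, HCl gas, Et2O, 0 °C) gives 2‑(benzyloxy)‑1‑(2,4,6‑trihydroxyphenyl)ethan‑1‑iminium chloride F1. Boiling F1 in water gives 2‑(benzyloxy)‑1‑(2,4,6‑trihydroxyphenyl)ethan‑1‑one F2. The polylithiated enolate of F2 (LiHMDS 5.5 equiv, THF, −78 °C → rt) is added to nitrile 3 to give the enaminone (E)‑3‑amino‑2‑(benzyloxy)‑3‑[(3R)‑3‑hydroxy‑2,2‑dimethyl‑3,4‑dihydro‑2H‑chromen‑6‑yl]‑1‑(2,4,6‑trihydroxyphenyl)prop‑2‑en‑1‑one F3. Warm aqueous HCl–AcOH hydrolyses F3 to diketone 10, which cyclodehydrates in the same pot to 11.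

Step 3 is next. The electron‑rich nitrile may add the glycolate enolate slowly, and the enolate can self‑condense on warming. The fallback sets out from 3 and comes back at 7. DIBAL‑H (2.2 equiv, CH2Cl2, −78 °C) reduces the nitrile to the N‑aluminated form of (3R)‑3‑hydroxy‑2,2‑dimethylchromane‑6‑carbaldimine F4. Rochelle‑salt work‑up hydrolyses F4 to (3R)‑3‑hydroxy‑2,2‑dimethylchromane‑6‑carbaldehyde F5. Aldol addition of enolate 5 (2.2 equiv, THF, −78 °C) gives ethyl 2‑(benzyloxy)‑3‑hydroxy‑3‑[(3R)‑3‑hydroxy‑2,2‑dimethyl‑3,4‑dihydro‑2H‑chromen‑6‑yl]propanoate F6 as a diastereomer mixture. Activated MnO2 (CH2Cl2, rt) oxidises only the benzylic carbinol of F6 and gives 7.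

Step 2 is third. Palladium can isomerise the epoxide to the chroman‑3‑one or begin to reduce the nitrile. The fallback sets out from 2 and comes back at 3. MgBr2·OEt2 (Et2O, 0 °C) opens 2 at the benzylic carbon with inversion to the trans‑bromohydrin (3S,4S)‑4‑bromo‑3‑hydroxy‑2,2‑dimethylchromane‑6‑carbonitrile F7. C‑3 is spatially unchanged; its descriptor changes only because bromine raises the rank of C‑4. Radical debromination (Bu3SnH, AIBN, benzene, 80 °C) then gives 3.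

**Further compounds**
F1 | step 4 | 2‑(benzyloxy)‑1‑(2,4,6‑trihydroxyphenyl)ethan‑1‑iminium chloride | [NH2+]=C(COCc1ccccc1)c1c(O)cc(O)cc1O.[Cl-]
F2 | step 4 | 2‑(benzyloxy)‑1‑(2,4,6‑trihydroxyphenyl)ethan‑1‑one | O=C(COCc1ccccc1)c1c(O)cc(O)cc1O
F3 | step 4 | (E)‑3‑amino‑2‑(benzyloxy)‑3‑[(3R)‑3‑hydroxy‑2,2‑dimethyl‑3,4‑dihydro‑2H‑chromen‑6‑yl]‑1‑(2,4,6‑trihydroxyphenyl)prop‑2‑en‑1‑one | CC1(C)Oc2ccc(/C(N)=C(\OCc3ccccc3)C(=O)c4c(O)cc(O)cc4O)cc2C[C@H]1O
F4 | step 3 | (3R)‑3‑hydroxy‑2,2‑dimethylchromane‑6‑carbaldimine (formed as its N‑aluminium adduct) | CC1(C)Oc2ccc(C=N)cc2C[C@H]1O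
F5 | step 3 | (3R)‑3‑hydroxy‑2,2‑dimethylchromane‑6‑carbaldehyde | CC1(C)Oc2ccc(C=O)cc2C[C@H]1O
F6 | step 3 | ethyl 2‑(benzyloxy)‑3‑hydroxy‑3‑[(3R)‑3‑hydroxy‑2,2‑dimethyl‑3,4‑dihydro‑2H‑chromen‑6‑yl]propanoate (diastereomer mixture at the two new centres) | CC1(C)Oc2ccc(C(O)C(OCc3ccccc3)C(=O)OCC)cc2C[C@H]1O
F7 | step 2 | (3S,4S)‑4‑bromo‑3‑hydroxy‑2,2‑dimethylchromane‑6‑carbonitrile (trans) | CC1(C)Oc2ccc(C#N)cc2[C@H](Br)[C@H]1O
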